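## The problem

Lespecyrtin E3 (30) is a (6aR,11aR)-pterocarpan. A chroman (rings A and B) is cis-fused to a dihydrobenzofuran (rings C and D), a 2,2-dimethyl-2H-pyran (ring E) is annulated across C7–C8, prenyl groups sit on C2 and C10, and C3 and C9 carry free phenols. The only stereocentres, C6a and C11a, are adjacent. Because the 6/5 fusion can only be cis, C6a dictates C11a whenever the O11–C11a bond is closed through the benzylic cation, so only C6a has to be set in absolute terms. Ring D is the real obstacle: all six carbons are substituted (C6a on C6b, the ring E carbon on C7, O8, O9, prenyl on C10, O11 on C10a), and arene substitution offers no reliable way to place a prenyl group between two oxygens while keeping C7 open. The functionality is fragile: ortho-prenylphenols cyclise to chromans in acid, the chromene and prenyl alkenes exclude hydrogenolysis and strong oxidants, the C11a–O11 bond ionises in acid, and the electron-rich phenols oxidise easily. The enabling feature is that O8 and O11 are para on ring D, with the O9-bearing carbon and the prenyl-bearing C10 between them on one side and C7/C6b on the other. That is a 2-alkoxy-3-alkyl-1,4-benzoquinone with one CH and one carbon substituent, which a squarate-derived 4-alkynyl-4-hydroxycyclobutenone delivers by thermal ring expansion: the four-membered ring supplies C8, C9, C10 and C10a with their oxygens and the prenyl group, and the alkyne supplies C7 and C6b with C6a attached.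

## Retrosynthesis

**Protecting groups (30 ⇐ 29 ⇐ 28).** The O9–CH3 bond and the O3–Si bond are cut last. The methyl group is what the squarate leaves on O9, and it is needed until ring E is in place. Thiolate demethylation (SN2 at methyl) is preferred over any acid-labile group because of the ortho-prenylphenols. The silyl group on O3 is removed first with fluoride, so that the last step starts from the defined phenol 29.

**Ring E (28 ⇐ 27 ⇐ 25 + 26).** The O8–C and C7–C bonds of the pyran are cut. An aryl 1,1-dimethylpropargyl ether (27) rearranges only to C7, the single free position ortho to O8, because C9 is blocked by the methoxy group. This requires O8–H to be the only free phenol, which is the case in 25.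

**Ring C (25 ⇐ 24 ⇐ 23).** The O11–C11a bond is cut. In hydroquinone 24 only the C10a hydroxyl can reach C11a; the C8 hydroxyl is meta to C6b. The benzylic silyl ether ionises readily (O5 ortho, silyloxy para), closure can only be cis, and the C11a configuration of the precursor is therefore irrelevant. Hydroquinone 24 is the reduction product of quinone 23.

**Ring D, the key cut (23 ⇐ 22 ⇐ 21).** The C10a–C6b bond is cut and ring D is traced back through alkynyl ketene 22 to a cyclobutenone and an alkyne. Cutting C6a–C6b instead would require coupling a secondary alkyl centre to a hexasubstituted arene, and building ring D by substitution leaves the pattern problem unsolved. The chosen cut turns regiochemistry into the connectivity of 21. The forward reaction must close six- rather than five-membered, tolerate two silyl ethers and two prenyl groups, and leave C6a untouched.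

**Fragment union (21 ⇐ 20 + 19, 20 ⇐ 13).** The carbinol–alkyne bond is cut. Lithium acetylide 20 should attack the carbonyl of 19 that lies next to the methoxy-bearing carbon (an enone carbonyl), not the vinylogous ester carbonyl. This decides which quinone oxygen becomes O8 and which O11. The two halves are of similar size.

**Cyclobutenedione (19 ⇐ 17 + 18, 17 ⇐ 16 ⇐ 14 + 15).** Prenyl-metal reagents attack carbonyl groups through their substituted terminus and would install the 1,1-dimethylallyl isomer. The side chain is therefore introduced as allyl from 15 (adduct 16 is rearranged to 17) and extended to prenyl by cross-metathesis with 18.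

**C6a (13 ⇐ 12 ⇐ 11 ⇐ 10).** The stereocentre is set by transfer hydrogenation of the configurationally labile α-alkynyl ketone 10 with dynamic kinetic resolution. The cis alcohol 11 carries the right C3 and the minor trans isomer carries the wrong one, so it must be removed at this stage. Silylation (12) and C–Si cleavage give 13.

**Alkyne attachment (10 ⇐ 9 ⇐ 7 + 8).** The C3–C(sp) bond is cut to a 3-iodochromone and alkyne 8 (Sonogashira coupling). Conjugate reduction of 9 unmasks the ketone.

**Ring A (7 ⇐ 6 ⇐ 5 ⇐ 3 + 4, 3 ⇐ 2 ⇐ 1).** The pyranone is closed from enaminone 6 with iodination. The prenyl group is placed by Stille coupling of stannane 4 with iodide 3, whose iodine enters para to the free phenol of 2 and ortho to the silyl ether. Direct C-prenylation of 1 would favour the position between the oxygens.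

## Roads not taken

**Alternative 1:** The cut is C6a–C11a, the bond shared by rings B and C. A ring D aryldiazoacetate A1, with the ring A benzyl group already on O11, is decomposed by Rh2(S-PTTL)4 (a divalent rhodium carboxylate dimer). The carbene inserts into the benzylic C–H bond and closes ring C as the cis-2-aryl-2,3-dihydrobenzofuran-3-carboxylate A2.
- Merits: both stereocentres are made together, late, under catalyst control, and the ether linking the arenes is trivial.
- Weak points: ring D must enter as a finished pentasubstituted arene, so the regiochemical problem moves into the synthesis of A1. The carbene also has competitors: two prenyl alkenes (cyclopropanation, allylic insertion), the activated O–CH2–O hydrogens of the acetals, and ylide formation at the ether oxygen. After A2, ring B must still be closed (ester reduction, acidic unmasking of O5 beside prenyl groups, Mitsunobu etherification) and ring E built, so the count is not lower.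
- Comparison: in stereochemical economy this road is better than the chosen one, which sets C6a early and relays it. The chosen plan answers with a ring D fixed by connectivity and a key step that contains nothing reactive toward alkenes.

**Alternative 2:** The cut runs through ring B at C6–C6a and C11a–C11b. A Lewis acid ionises the ring A methoxymethyl ether A3 to an aryloxymethyl cation, which adds to the aryl-bearing carbon of the ring D β-methoxystyrene A4. Ring A then closes on the C11a oxocarbenium ion (oxa-Povarov annulation) to give 4-methoxyisoflavan A5, whose methoxy group later leaves for ring C closure.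
- Merits: it is the most convergent plan; two arenes of equal size are joined and ring B is formed in one operation, with ring E and both prenyl groups in place.
- Weak points: the stepwise cationic annulation offers no handle for absolute control at C6a, so a resolution would probably be needed. The Lewis acid must ionise an acetal beside two prenyl groups, a chromene and silyl ethers. A4 is again a hexasubstituted arene made by classical substitution.
- Comparison: it would be shorter if A4 were easy to obtain. The chosen plan sets against that a catalytic, predictable C6a and a neutral thermal key step.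

**Alternative 3:** The cut removes ring C at C6a–C6b and C11a–O11. The titanium TADDOLate from TiCl2(OiPr)2 (tetravalent titanium) and TADDOL binds 2-methoxy-3-prenyl-1,4-benzoquinone A6. The C3=C4 alkene of 2H-chromene A7 attacks the quinone CH para to the methoxy-bearing carbon, and the quinone oxygen closes on the benzylic cation to give pterocarpan A8.
- Merits: A8 is the same compound as 25, and this road reaches it in roughly half the steps from partners that each need only a few. On step economy it is the better plan.
- Weak points: the absolute configuration rests on a stoichiometric chiral Lewis acid with substrate-dependent induction. Both partners carry prenyl alkenes that are nucleophiles toward an activated quinone, and (2+2) and (5+2) adducts are the usual competitors of the (3+2) mode. The C10 prenyl group flanks the carbonyl that must become O11, and A7 is acid-sensitive.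
- Comparison: the chosen plan pays about eight more steps for a C6a set by a reduction of known facial sense, a ring D whose regiochemistry cannot go wrong once 21 exists, and no strong Lewis acid near the prenyl groups. If the selectivities of this road held, it would replace steps 1–14.

Key step: step 13

Remark on the chemistry: prenyl = 3-methylbut-2-en-1-yl, TIPS = triisopropylsilyl, TBS = tert-butyldimethylsilyl, TMS = trimethylsilyl; pterocarpan positions follow the usual numbering; reagents 4, 8, 15, 18 and 26 are assumed to be purchased.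

Step 1
Reactants: 1 2,4-dihydroxyacetophenone
Product: 2 1-[2-hydroxy-4-(TIPS-oxy)phenyl]ethan-1-one
Conditions: TIPSCl, imidazole, DMF, 0 °C to rt
Reagents that add atoms: triisopropylsilyl chloride, CC(C)[Si](Cl)(C(C)C)C(C)C
Why: Selective silyl ether formation: the 2-hydroxyl is tied up in a hydrogen bond to the acetyl carbonyl, so only the 4-hydroxyl should react.

Step 2
Reactants: 2 1-[2-hydroxy-4-(TIPS-oxy)phenyl]ethan-1-one
Product: 3 1-[2-hydroxy-5-iodo-4-(TIPS-oxy)phenyl]ethan-1-one
Conditions: N-iodosuccinimide, CF3CO2H (cat.), MeCN, 0 °C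
Reagents that add atoms: N-iodosuccinimide, O=C1CCC(=O)N1I
Why: Electrophilic aromatic iodination para to the free phenol; C3 is shielded between two oxygens and by the bulky silyl group, so C5 should be attacked.

Step 3
Reactants: 3 1-[2-hydroxy-5-iodo-4-(TIPS-oxy)phenyl]ethan-1-one; 4 tributyl(prenyl)stannane
Product: 5 1-[2-hydroxy-5-prenyl-4-(TIPS-oxy)phenyl]ethan-1-one
Conditions: Pd(PPh3)4 (5 mol %), DMF, 90 °C
Reagents that add atoms: none
Why: Stille coupling of an aryl iodide with an allylic stannane; reductive elimination from the less hindered allyl terminus should give the linear prenyl arene, and any branched isomer is removed by chromatography.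

Step 4
Reactants: 5 1-[2-hydroxy-5-prenyl-4-(TIPS-oxy)phenyl]ethan-1-one
Product: 7 3-iodo-6-prenyl-7-(TIPS-oxy)-4H-chromen-4-one, via enaminone 6 (not isolated)
Conditions: Me2NCH(OMe)2, toluene, 80 °C; concentrate; I2 (1.2 equiv), CHCl3, rt
Reagents that add atoms: N,N-dimethylformamide dimethyl acetal, COC(OC)N(C)C; iodine, II
Why: Condensation of the methyl ketone to the enaminone, then iodination at the enaminone carbon, closure by the phenol and loss of dimethylamine (iodocyclisation to a 3-iodochromone). The enaminone carbon is far more nucleophilic than the trisubstituted alkene, so the prenyl group should be spared.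

Step 5
Reactants: 7 3-iodo-6-prenyl-7-(TIPS-oxy)-4H-chromen-4-one; 8 ethynyltrimethylsilane
Product: 9 6-prenyl-7-(TIPS-oxy)-3-[(TMS)ethynyl]-4H-chromen-4-one
Conditions: PdCl2(PPh3)2 (3 mol %), CuI (6 mol %), Et3N, THF, rt
Reagents that add atoms: none
Why: Sonogashira coupling at the reactive α-iodoenone position; a tertiary amine base avoids ring opening of the chromone.

Step 6
Reactants: 9 6-prenyl-7-(TIPS-oxy)-3-[(TMS)ethynyl]-4H-chromen-4-one
Product: 10 rac-6-prenyl-7-(TIPS-oxy)-3-[(TMS)ethynyl]chroman-4-one
Conditions: LiBH(s-Bu)3 (L-Selectride, 1.1 equiv), THF, −78 °C; AcOH, −78 °C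
Reagents that add atoms: none
Why: Conjugate (1,4) hydride reduction of the chromone at unhindered C2; the ketone stays masked as its enolate until the cold acid quench, which should protonate kinetically at C3.

Step 7
Reactants: 10 rac-6-prenyl-7-(TIPS-oxy)-3-[(TMS)ethynyl]chroman-4-one
Product: 11 (3R,4R)-6-prenyl-7-(TIPS-oxy)-3-[(TMS)ethynyl]chroman-4-ol (cis)
Conditions: RuCl[(R,R)-TsDPEN](p-cymene) (2 mol %), HCO2H–Et3N (5:2), EtOAc, 35 °C; chromatographic removal of the trans isomer
Reagents that add atoms: none
Why: Asymmetric transfer hydrogenation with dynamic kinetic resolution: the α-alkynyl ketone should racemise through its enol faster than it is reduced, the (R,R)-catalyst delivers hydride to the aryl ketone face that gives the 4R carbinol, and it prefers the 3R ketone, in which hydride enters anti to the alkynyl group. The minor trans isomer carries the opposite C3 configuration and must be removed here, because C4 is erased later and C3 becomes C6a.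

Step 8
Reactants: 11 (3R,4R)-6-prenyl-7-(TIPS-oxy)-3-[(TMS)ethynyl]chroman-4-ol
Product: 12 (3R,4R)-4-(TBS-oxy)-6-prenyl-7-(TIPS-oxy)-3-[(TMS)ethynyl]chromane
Conditions: TBSOTf, 2,6-lutidine, CH2Cl2, −78 to 0 °C
Reagents that add atoms: tert-butyldimethylsilyl trifluoromethanesulfonate, CC(C)(C)[Si](C)(C)OS(=O)(=O)C(F)(F)F
Why: Silylation of a hindered secondary benzylic alcohol with a silyl triflate under non-ionising basic conditions; both stereocentres are untouched.

Step 9
Reactants: 12 (3R,4R)-4-(TBS-oxy)-6-prenyl-7-(TIPS-oxy)-3-[(TMS)ethynyl]chromane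
Product: 13 (3R,4R)-4-(TBS-oxy)-3-ethynyl-6-prenyl-7-(TIPS-oxy)chromane
Conditions: K2CO3 (0.3 equiv), MeOH–THF, 0 °C
Reagents that add atoms: none
Why: Methanolysis of the C(sp)–Si bond, which is much faster than attack on the hindered aryl TIPS ether or the alkyl TBS ether under these cold, substoichiometric conditions.

Step 10
Reactants: 14 dimethyl squarate; 15 allylmagnesium bromide
Product: 17 3-allyl-4-methoxycyclobut-3-ene-1,2-dione, via bromomagnesium alkoxide 16 (not isolated)
Conditions: THF, −78 °C; (CF3CO)2O, −78 to 0 °C; aq. NaHCO3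
Reagents that add atoms: water, O
Why: 1,2-Addition of the Grignard reagent to one squarate carbonyl, then acylation and ionisation of the tertiary alkoxide and hydrolysis of the methoxy-stabilised cation (the standard squarate-to-3-alkyl-4-alkoxycyclobutenedione rearrangement).

Step 11
Reactants: 17 3-allyl-4-methoxycyclobut-3-ene-1,2-dione; 18 2-methylbut-2-ene
Product: 19 3-methoxy-4-prenylcyclobut-3-ene-1,2-dione
Conditions: RuCl2(H2IMes)(=CH-C6H4-2-OiPr) (second-generation Hoveyda–Grubbs catalyst, 3 mol %), 2-methylbut-2-ene–CH2Cl2 (1:1), 35 °C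
Reagents that add atoms: none
Why: Olefin cross-metathesis of a terminal allyl group with excess 2-methylbut-2-ene, an established way to turn allyl into prenyl; the tetrasubstituted ring alkene is inert to the catalyst.

Step 12
Reactants: 13 (3R,4R)-4-(TBS-oxy)-3-ethynyl-6-prenyl-7-(TIPS-oxy)chromane; 19 3-methoxy-4-prenylcyclobut-3-ene-1,2-dione
Product: 21 4-{[(3R,4R)-4-(TBS-oxy)-6-prenyl-7-(TIPS-oxy)chroman-3-yl]ethynyl}-4-hydroxy-3-methoxy-2-prenylcyclobut-2-en-1-one (both carbinol epimers), via lithium acetylide 20 (not isolated)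
Conditions: n-BuLi (1.0 equiv), THF, −78 °C; add to 19 (1.3 equiv), THF, −78 °C; aq. NH4Cl
Reagents that add atoms: none
Why: 1,2-Addition of a lithium acetylide to a cyclobutenedione; the carbonyl next to the methoxy-bearing carbon is an enone carbonyl and the other a deactivated vinylogous ester, so attack should occur at the former. Inverse addition at −78 °C limits deprotonation of the acidic prenyl CH2, and the carbinol epimers are used together.

Step 13
Reactants: 21 4-{[(3R,4R)-4-(TBS-oxy)-6-prenyl-7-(TIPS-oxy)chroman-3-yl]ethynyl}-4-hydroxy-3-methoxy-2-prenylcyclobut-2-en-1-one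
Product: 23 2-methoxy-3-prenyl-5-[(3R,4R)-4-(TBS-oxy)-6-prenyl-7-(TIPS-oxy)chroman-3-yl]-1,4-benzoquinone, via alkynyl ketene 22 (not isolated)
Conditions: degassed toluene, 110 °C, argon, 1–2 h
Reagents that add atoms: none
Why: Thermal conrotatory 4π opening of the cyclobutenone, with the hydroxyl rotating outward, gives the (Z)-enynyl ketene 22 in which the alkyne lies cis to the ketene. The ketene carbon (future C10a) bonds to the distal alkyne carbon (future C6b), closing ring D in the six-membered (6-endo-dig) mode rather than the five-membered (5-exo-dig) mode at the proximal carbon, and the resulting diradical collapses to the quinone by transfer of the hydroxyl hydrogen to C7. The closest known reaction type is the Moore rearrangement of 4-alkynyl-4-hydroxycyclobutenones to 1,4-benzoquinones. No stereocentre is formed: both carbinol epimers of 21 converge and C6a is a spectator. The selectivity needed is six- over five-membered closure, which the alkyl (non-radical-stabilising) substituent on the alkyne should secure. The quinone regiochemistry follows from the connectivity of 21: the carbinol carbon becomes C8 (flanked by C9–OMe and C7–H) and the ketene carbon becomes C10a (next to prenyl-bearing C10). Neutral, base-free conditions and a short reaction time protect the silyl ethers, the prenyl groups and the C6a–H centre, which is quinone-allylic in 23. Release of cyclobutene strain and formation of the quinone drive the step.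

Step 14
Reactants: 23 2-methoxy-3-prenyl-5-[(3R,4R)-4-(TBS-oxy)-6-prenyl-7-(TIPS-oxy)chroman-3-yl]-1,4-benzoquinone
Product: 25 (6aR,11aR)-8-hydroxy-9-methoxy-2,10-diprenyl-3-(TIPS-oxy)pterocarpan, via hydroquinone 24 (not isolated)
Conditions: Na2S2O4, EtOAc–H2O, rt, argon; dry and concentrate; BF3·OEt2 (0.3 equiv), CH2Cl2, −78 to −30 °C
Reagents that add atoms: none
Why: Quinone reduction, then Lewis-acid ionisation of the benzylic silyl ether (cation stabilised by O5 ortho and the silyloxy group para) and capture by the C10a hydroxyl, as in the classical isoflavan-4-ol to pterocarpan closure. The 6/5 fusion can only be cis, so C6a (R) sets C11a (R); the C8 hydroxyl cannot reach C11a, and the low temperature should spare the prenyl groups.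

Step 15
Reactants: 25 (6aR,11aR)-8-hydroxy-9-methoxy-2,10-diprenyl-3-(TIPS-oxy)pterocarpan; 26 3-chloro-3-methylbut-1-yne
Product: 27 (6aR,11aR)-9-methoxy-8-[(2-methylbut-3-yn-2-yl)oxy]-2,10-diprenyl-3-(TIPS-oxy)pterocarpan
Conditions: CuCl2·2H2O (1 mol %), DBU, MeCN, 0 °C, argon
Reagents that add atoms: none
Why: Copper-catalysed O-alkylation of a phenol with a tertiary propargylic chloride; O8–H is the only free hydroxyl.

Step 16
Reactants: 27 (6aR,11aR)-9-methoxy-8-[(2-methylbut-3-yn-2-yl)oxy]-2,10-diprenyl-3-(TIPS-oxy)pterocarpan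
Product: 28 9-O-methyl-3-O-TIPS-lespecyrtin E3, the (6aR,11aR)-pterocarpan with 9-OMe, 3-OTIPS, 2,10-diprenyl and a 2,2-dimethyl-2H-pyran fused at C7–C8 (oxygen on C8)
Conditions: o-xylene, 140 °C, argon
Reagents that add atoms: none
Why: Aromatic propargyl Claisen rearrangement to C7, the only free ortho position (C9 is blocked by OMe), followed by 1,5-hydrogen shift and oxa-6π electrocyclisation, closes ring E.

Step 17
Reactants: 28 9-O-methyl-3-O-TIPS-lespecyrtin E3
Product: 29 9-O-methyllespecyrtin E3
Conditions: Bu4NF, THF, 0 °C; aq. NH4Cl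
Reagents that add atoms: none
Why: Fluoride cleavage of the aryl silyl ether under non-acidic conditions that leave the chromene, prenyl groups and pterocarpan core alone.

Step 18
Reactants: 29 9-O-methyllespecyrtin E3
Product: 30 lespecyrtin E3
Conditions: NaSEt (6 equiv), degassed DMF, 120 °C, argon; aq. NH4Cl
Reagents that add atoms: none
Why: Thiolate demethylation by SN2 attack at the methyl group; the O9 methyl ether is flanked on both sides and twisted out of conjugation, which favours it over the ring ether carbons, and the basic medium avoids acid-induced cyclisation of the prenylphenols.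

## Compound list

1 | 2,4-dihydroxyacetophenone | CC(=O)c1ccc(O)cc1O | starting material
2 | 1-[2-hydroxy-4-(TIPS-oxy)phenyl]ethan-1-one | CC(=O)c1ccc(O[Si](C(C)C)(C(C)C)C(C)C)cc1O | intermediate
3 | 1-[2-hydroxy-5-iodo-4-(TIPS-oxy)phenyl]ethan-1-one | CC(=O)c1cc(I)c(O[Si](C(C)C)(C(C)C)C(C)C)cc1O | intermediate
4 | tributyl(prenyl)stannane | CCCC[Sn](CCCC)(CCCC)CC=C(C)C | starting material
5 | 1-[2-hydroxy-5-prenyl-4-(TIPS-oxy)phenyl]ethan-1-one | CC(=O)c1cc(CC=C(C)C)c(O[Si](C(C)C)(C(C)C)C(C)C)cc1O | intermediate
6 | (E)-3-(dimethylamino)-1-[2-hydroxy-5-prenyl-4-(TIPS-oxy)phenyl]prop-2-en-1-one | CN(C)/C=C/C(=O)c1cc(CC=C(C)C)c(O[Si](C(C)C)(C(C)C)C(C)C)cc1O | intermediate (not isolated)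
7 | 3-iodo-6-prenyl-7-(TIPS-oxy)-4H-chromen-4-one | O=c1c(I)coc2cc(O[Si](C(C)C)(C(C)C)C(C)C)c(CC=C(C)C)cc12 | intermediate
8 | ethynyltrimethylsilane | C#C[Si](C)(C)C | starting material
9 | 6-prenyl-7-(TIPS-oxy)-3-[(TMS)ethynyl]-4H-chromen-4-one | O=c1c(C#C[Si](C)(C)C)coc2cc(O[Si](C(C)C)(C(C)C)C(C)C)c(CC=C(C)C)cc12 | intermediate
10 | rac-6-prenyl-7-(TIPS-oxy)-3-[(TMS)ethynyl]chroman-4-one | O=C1C(C#C[Si](C)(C)C)COc2cc(O[Si](C(C)C)(C(C)C)C(C)C)c(CC=C(C)C)cc21 | intermediate
11 | (3R,4R)-6-prenyl-7-(TIPS-oxy)-3-[(TMS)ethynyl]chroman-4-ol (cis) | CC(C)=CCc1cc2c(cc1O[Si](C(C)C)(C(C)C)C(C)C)OC[C@@H](C#C[Si](C)(C)C)[C@H]2O | intermediate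
12 | (3R,4R)-4-(TBS-oxy)-6-prenyl-7-(TIPS-oxy)-3-[(TMS)ethynyl]chromane | CC(C)=CCc1cc2c(cc1O[Si](C(C)C)(C(C)C)C(C)C)OC[C@@H](C#C[Si](C)(C)C)[C@H]2O[Si](C)(C)C(C)(C)C | intermediate
13 | (3R,4R)-4-(TBS-oxy)-3-ethynyl-6-prenyl-7-(TIPS-oxy)chromane | CC(C)=CCc1cc2c(cc1O[Si](C(C)C)(C(C)C)C(C)C)OC[C@@H](C#C)[C@H]2O[Si](C)(C)C(C)(C)C | intermediate
14 | dimethyl squarate (3,4-dimethoxycyclobut-3-ene-1,2-dione) | COC1=C(OC)C(=O)C1=O | starting material
15 | allylmagnesium bromide | C=CC[Mg]Br | starting material
16 | bromomagnesium alkoxide of 4-allyl-4-hydroxy-2,3-dimethoxycyclobut-2-en-1-one | COC1=C(OC)C(CC=C)(O[Mg]Br)C1=O | intermediate (not isolated)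
17 | 3-allyl-4-methoxycyclobut-3-ene-1,2-dione | COC1=C(CC=C)C(=O)C1=O | intermediate
18 | 2-methylbut-2-ene | CC=C(C)C | starting material
19 | 3-methoxy-4-prenylcyclobut-3-ene-1,2-dione | COC1=C(CC=C(C)C)C(=O)C1=O | intermediate
20 | lithium acetylide of 13 | CC(C)=CCc1cc2c(cc1O[Si](C(C)C)(C(C)C)C(C)C)OC[C@@H](C#C[Li])[C@H]2O[Si](C)(C)C(C)(C)C | intermediate (not isolated)
21 | 4-{[(3R,4R)-4-(TBS-oxy)-6-prenyl-7-(TIPS-oxy)chroman-3-yl]ethynyl}-4-hydroxy-3-methoxy-2-prenylcyclobut-2-en-1-one (carbinol epimers) | CC(C)=CCc1cc2c(cc1O[Si](C(C)C)(C(C)C)C(C)C)OC[C@@H](C#CC1(O)C(OC)=C(CC=C(C)C)C1=O)[C@H]2O[Si](C)(C)C(C)(C)C | intermediate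
22 | (Z)-4-hydroxy-3-methoxy-2-prenyl-6-[(3R,4R)-4-(TBS-oxy)-6-prenyl-7-(TIPS-oxy)chroman-3-yl]hexa-1,3-dien-5-yn-1-one (ketene) | CC(C)=CCc1cc2c(cc1O[Si](C(C)C)(C(C)C)C(C)C)OC[C@@H](C#C/C(O)=C(OC)\C(CC=C(C)C)=C=O)[C@H]2O[Si](C)(C)C(C)(C)C | intermediate (not isolated)
23 | 2-methoxy-3-prenyl-5-[(3R,4R)-4-(TBS-oxy)-6-prenyl-7-(TIPS-oxy)chroman-3-yl]-1,4-benzoquinone | CC(C)=CCc1cc2c(cc1O[Si](C(C)C)(C(C)C)C(C)C)OC[C@@H](C1=CC(=O)C(OC)=C(CC=C(C)C)C1=O)[C@H]2O[Si](C)(C)C(C)(C)C | intermediate
24 | 3-methoxy-2-prenyl-6-[(3R,4R)-4-(TBS-oxy)-6-prenyl-7-(TIPS-oxy)chroman-3-yl]benzene-1,4-diol | CC(C)=CCc1cc2c(cc1O[Si](C(C)C)(C(C)C)C(C)C)OC[C@@H](c1cc(O)c(OC)c(CC=C(C)C)c1O)[C@H]2O[Si](C)(C)C(C)(C)C | intermediate (not isolated)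
25 | (6aR,11aR)-8-hydroxy-9-methoxy-2,10-diprenyl-3-(TIPS-oxy)pterocarpan | CC(C)=CCc1cc2c(cc1O[Si](C(C)C)(C(C)C)C(C)C)OC[C@H]1c3cc(O)c(OC)c(CC=C(C)C)c3O[C@@H]21 | intermediate
26 | 3-chloro-3-methylbut-1-yne | C#CC(C)(C)Cl | starting material
27 | (6aR,11aR)-9-methoxy-8-[(2-methylbut-3-yn-2-yl)oxy]-2,10-diprenyl-3-(TIPS-oxy)pterocarpan | CC(C)=CCc1cc2c(cc1O[Si](C(C)C)(C(C)C)C(C)C)OC[C@H]1c3cc(OC(C)(C)C#C)c(OC)c(CC=C(C)C)c3O[C@@H]21 | intermediate
28 | 9-O-methyl-3-O-TIPS-lespecyrtin E3 | CC(C)=CCc1cc2c(cc1O[Si](C(C)C)(C(C)C)C(C)C)OC[C@H]1c3c4c(c(OC)c(CC=C(C)C)c3O[C@@H]21)OC(C)(C)C=C4 | intermediate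
29 | 9-O-methyllespecyrtin E3 | CC(C)=CCc1cc2c(cc1O)OC[C@H]1c3c4c(c(OC)c(CC=C(C)C)c3O[C@@H]21)OC(C)(C)C=C4 | intermediate
30 | lespecyrtin E3, (6aR,11aR) | CC(C)=CCc1cc2c(cc1O)OC[C@H]1c3c4c(c(O)c(CC=C(C)C)c3O[C@@H]21)OC(C)(C)C=C4 | target

## Step count and uncertain steps

Total: 18 steps. Longest linear sequence: 16 steps (steps 1–9 and 12–18 from 1); the squarate branch contributes steps 10 and 11.

**Step 13 (key step).**
- What may go wrong: closure of the ketene on the proximal alkyne carbon (five-membered ring) in competition with the six-membered closure, diversion of the diradical by hydrogen abstraction from the medium, and slow loss of configuration at C6a by quinone/quinone-methide tautomerism if heating is prolonged.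
- Fallback: starting from 13, hydrozirconation with Cp2Zr(H)Cl and iodinolysis gives the (E)-vinyl iodide F1. Iodine–lithium exchange (t-BuLi, Et2O, −78 °C) and addition to 19 gives the 4-alkenyl-4-hydroxycyclobutenone F2. Its thermolysis (toluene, 110 °C, argon) runs through 4π opening and 6π electrocyclisation of a dienyl ketene, a closed-shell path with no five-membered alternative, and after tautomerisation gives hydroquinone 24. The route is rejoined at 24 for the acid closure of step 14. The same C10a–C6b bond forms and the same ring D closes.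

**Step 7.**
- What may go wrong: reduction outrunning racemisation, isomerisation of the β,γ-alkynyl ketone to the conjugated allenyl ketone in the amine-containing medium, or weak cis/trans discrimination by the slender alkynyl group. Each lowers the enantiomeric purity at the future C6a.
- Fallback: from 10, reduction with LiBH(s-Bu)3 at −78 °C (hydride anti to the alkynyl group) gives the racemic cis-alcohol F3. Lipase PS (Burkholderia cepacia) with vinyl acetate acylates one enantiomer, by the empirical rule for benzylic secondary alcohols the 4R one, giving acetate F4 and leaving the (3S,4S)-alcohol F5, which can be oxidised back to 10 and recycled. Reductive removal of the acetyl group from F4 with i-Bu2AlH at −78 °C returns to the route at 11. The identity of the acylated enantiomer would have to be checked before material is carried on.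

**Step 11.**
- What may go wrong: migration of the allyl double bond into conjugation with the cyclobutenedione under the action of ruthenium hydride species, or stalling of the catalyst by chelation to the dione carbonyls; the doubly activated CH2 of 17 also makes it sensitive to base.
- Fallback: from 14, prenylbarium chloride (prenyl chloride and activated barium from BaI2 and lithium biphenylide, THF, −78 °C), an allylic reagent known to attack carbonyl groups through its unsubstituted terminus, gives the 1,2-adduct F6. Trifluoroacetic anhydride then converts F6 into 19, where the route is rejoined.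

**Step 14.**
- What may go wrong: protonation of the C10 prenyl alkene and capture by the neighbouring C10a hydroxyl (chroman formation) competing with ionisation of the hindered silyl ether, E1 loss of H6a from the C11a cation, and re-oxidation of the hydroquinone during handling.
- Fallback: from 23, HF·pyridine in THF–pyridine at 0 °C removes the secondary alkyl silyl ether while the aryl silyl ether stays, giving quinone alcohol F7. Na2S2O4 then gives hydroquinone alcohol F8, a 2′-hydroxyisoflavan-4-ol. It should close to 25 under the very mild conditions typical of that class (pyridinium p-toluenesulfonate, CH2Cl2, rt), because a free benzylic hydroxyl ionises far more readily than its silyl ether.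

**Step 18.**
- What may go wrong: attack of the thiolate at C6 or C11a in competition with the methyl group (opening ring B or C), and degradation of the electron-rich bis-phenoxide at 120 °C.
- Fallback: from 23, hydrolysis of the vinylogous ester with LiOH in aqueous THF at 0 °C gives hydroxyquinone F9. Na2S2O4 reduction gives benzenetriol F10, which closes with BF3·OEt2 as in step 14 to the 8,9-dihydroxypterocarpan F11. Copper-catalysed propargylation with 26 at the less hindered O8 gives F12; an ether at O9 could not rearrange because both its ortho positions are substituted. Heating in o-xylene gives chromene F13, and Bu4NF removes the TIPS group to reach 30 without any demethylation.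

## Further compounds

F1 | step 13 | (3R,4R)-4-(TBS-oxy)-3-[(E)-2-iodoethenyl]-6-prenyl-7-(TIPS-oxy)chromane | CC(C)=CCc1cc2c(cc1O[Si](C(C)C)(C(C)C)C(C)C)OC[C@@H](/C=C/I)[C@H]2O[Si](C)(C)C(C)(C)C
F2 | step 13 | 4-{(E)-2-[(3R,4R)-4-(TBS-oxy)-6-prenyl-7-(TIPS-oxy)chroman-3-yl]ethenyl}-4-hydroxy-3-methoxy-2-prenylcyclobut-2-en-1-one | CC(C)=CCc1cc2c(cc1O[Si](C(C)C)(C(C)C)C(C)C)OC[C@@H](/C=C/C1(O)C(OC)=C(CC=C(C)C)C1=O)[C@H]2O[Si](C)(C)C(C)(C)C
F3 | step 7 | rac-cis-6-prenyl-7-(TIPS-oxy)-3-[(TMS)ethynyl]chroman-4-ol (racemate; the 3R,4R enantiomer is drawn) | CC(C)=CCc1cc2c(cc1O[Si](C(C)C)(C(C)C)C(C)C)OC[C@@H](C#C[Si](C)(C)C)[C@H]2O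
F4 | step 7 | (3R,4R)-6-prenyl-7-(TIPS-oxy)-3-[(TMS)ethynyl]chroman-4-yl acetate | CC(C)=CCc1cc2c(cc1O[Si](C(C)C)(C(C)C)C(C)C)OC[C@@H](C#C[Si](C)(C)C)[C@H]2OC(C)=O
F5 | step 7 | (3S,4S)-6-prenyl-7-(TIPS-oxy)-3-[(TMS)ethynyl]chroman-4-ol | CC(C)=CCc1cc2c(cc1O[Si](C(C)C)(C(C)C)C(C)C)OC[C@H](C#C[Si](C)(C)C)[C@@H]2O
F6 | step 11 | 4-hydroxy-2,3-dimethoxy-4-prenylcyclobut-2-en-1-one | COC1=C(OC)C(O)(CC=C(C)C)C1=O
F7 | step 14 | 5-[(3R,4R)-4-hydroxy-6-prenyl-7-(TIPS-oxy)chroman-3-yl]-2-methoxy-3-prenyl-1,4-benzoquinone | CC(C)=CCc1cc2c(cc1O[Si](C(C)C)(C(C)C)C(C)C)OC[C@@H](C1=CC(=O)C(OC)=C(CC=C(C)C)C1=O)[C@H]2O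
F8 | step 14 | 6-[(3R,4R)-4-hydroxy-6-prenyl-7-(TIPS-oxy)chroman-3-yl]-3-methoxy-2-prenylbenzene-1,4-diol | CC(C)=CCc1cc2c(cc1O[Si](C(C)C)(C(C)C)C(C)C)OC[C@@H](c1cc(O)c(OC)c(CC=C(C)C)c1O)[C@H]2O
F9 | step 18 | 2-hydroxy-3-prenyl-5-[(3R,4R)-4-(TBS-oxy)-6-prenyl-7-(TIPS-oxy)chroman-3-yl]-1,4-benzoquinone | CC(C)=CCc1cc2c(cc1O[Si](C(C)C)(C(C)C)C(C)C)OC[C@@H](C1=CC(=O)C(O)=C(CC=C(C)C)C1=O)[C@H]2O[Si](C)(C)C(C)(C)C
F10 | step 18 | 3-prenyl-5-[(3R,4R)-4-(TBS-oxy)-6-prenyl-7-(TIPS-oxy)chroman-3-yl]benzene-1,2,4-triol | CC(C)=CCc1cc2c(cc1O[Si](C(C)C)(C(C)C)C(C)C)OC[C@@H](c1cc(O)c(O)c(CC=C(C)C)c1O)[C@H]2O[Si](C)(C)C(C)(C)C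
F11 | step 18 | (6aR,11aR)-8,9-dihydroxy-2,10-diprenyl-3-(TIPS-oxy)pterocarpan | CC(C)=CCc1cc2c(cc1O[Si](C(C)C)(C(C)C)C(C)C)OC[C@H]1c3cc(O)c(O)c(CC=C(C)C)c3O[C@@H]21
F12 | step 18 | (6aR,11aR)-9-hydroxy-8-[(2-methylbut-3-yn-2-yl)oxy]-2,10-diprenyl-3-(TIPS-oxy)pterocarpan | CC(C)=CCc1cc2c(cc1O[Si](C(C)C)(C(C)C)C(C)C)OC[C@H]1c3cc(OC(C)(C)C#C)c(O)c(CC=C(C)C)c3O[C@@H]21
F13 | step 18 | 3-O-TIPS-lespecyrtin E3 | CC(C)=CCc1cc2c(cc1O[Si](C(C)C)(C(C)C)C(C)C)OC[C@H]1c3c4c(c(O)c(CC=C(C)C)c3O[C@@H]21)OC(C)(C)C=C4
A1 | alternative 1 | methyl 2-diazo-2-[5-(methoxymethoxy)-3-prenyl-4-(TIPS-oxy)-2-{[2-(methoxymethoxy)-5-prenyl-4-(TIPS-oxy)benzyl]oxy}phenyl]acetate | COC(=O)C(=[N+]=[N-])c1cc(OCOC)c(O[Si](C(C)C)(C(C)C)C(C)C)c(CC=C(C)C)c1OCc1cc(CC=C(C)C)c(O[Si](C(C)C)(C(C)C)C(C)C)cc1OCOC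
A2 | alternative 1 | methyl cis-2-(ring A aryl)-2,3-dihydrobenzofuran-3-carboxylate with C6a and C11a as in 30 | COC(=O)[C@H]1c2cc(OCOC)c(O[Si](C(C)C)(C(C)C)C(C)C)c(CC=C(C)C)c2O[C@H]1c1cc(CC=C(C)C)c(O[Si](C(C)C)(C(C)C)C(C)C)cc1OCOC
A3 | alternative 2 | 1-(methoxymethoxy)-4-prenyl-3-(TIPS-oxy)benzene | COCOc1ccc(CC=C(C)C)c(O[Si](C(C)C)(C(C)C)C(C)C)c1
A4 | alternative 2 | 5-(2-methoxyethenyl)-2,2-dimethyl-7-prenyl-6,8-bis(TBS-oxy)-2H-chromene | COC=Cc1c2C=CC(C)(C)Oc2c(O[Si](C)(C)C(C)(C)C)c(CC=C(C)C)c1O[Si](C)(C)C(C)(C)C
A5 | alternative 2 | 4-methoxyisoflavan with C6a as in 30 (C11a epimers) | CC(C)=CCc1cc2c(cc1O[Si](C(C)C)(C(C)C)C(C)C)OC[C@@H](c1c3C=CC(C)(C)Oc3c(O[Si](C)(C)C(C)(C)C)c(CC=C(C)C)c1O[Si](C)(C)C(C)(C)C)C2OC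
A6 | alternative 3 | 2-methoxy-3-prenyl-1,4-benzoquinone | COC1=C(CC=C(C)C)C(=O)C=CC1=O
A7 | alternative 3 | 6-prenyl-7-(TIPS-oxy)-2H-chromene | CC(C)=CCc1cc2C=CCOc2cc1O[Si](C(C)C)(C(C)C)C(C)C
A8 | alternative 3 | (6aR,11aR)-8-hydroxy-9-methoxy-2,10-diprenyl-3-(TIPS-oxy)pterocarpan (identical with 25) | CC(C)=CCc1cc2c(cc1O[Si](C(C)C)(C(C)C)C(C)C)OC[C@H]1c3cc(O)c(OC)c(CC=C(C)C)c3O[C@@H]21
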